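Read the runs as one clock before reckoning any flask.

| flask | substrate | temperature | remark | time |
|---|---|---|---|---|
| dawn | 0.67 M | −20 °C | run made earlier |  |
| midnight | 1.5 M | 15 °C | run made earlier |  |
| violet | 1.0 M | 25 °C |  | 2.0 min |
| teal | 1.0 M | 5 °C |  | 2.0 min |
| grey | 1.0 M | 45 °C |  | 2.0 min |
| green | 1.0 M | −15 °C |  | 2.0 min |

| run | time / min | target / % | substrate / % |
|---|---|---|---|
| dawn | 1.50 | 0 | 86.4 |
| dawn | 5.00 | 0.6 | 64.0 |
| dawn | 8.00 | 3.0 | 50.5 |
| dawn | 12.0 | 4.3 | 37.4 |
| dawn | 20.0 | 6.7 | 22.2 |
| dawn | 25.0 | 8.7 | 17.0 |
| midnight | 0.250 | 8.5 | 22.8 |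
| midnight | 0.833 | 18.9 | 1.4 |
| midnight | 1.33 | 20.5 | 0.5 |
| midnight | 2.00 | 20.3 | 0.3 |
| midnight | 3.00 | 19.8 | 0.4 |
| midnight | 4.00 | 20.1 | 0.2 |

(each reading ± 0.5 percentage points)

1. the best flask by amount of target, in percent of the substrate charged; "all alike" if 1.5 percentage points covers them all (violet / teal / grey / green / all alike)
2. amount of target at the end, in percent of the substrate charged, violet
3. amount of target at the end, in percent of the substrate charged, teal
4. amount of target at the end, in percent of the substrate charged, grey
5. amount of target at the end, in percent of the substrate charged, green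

- the analysis behind the earlier runs scatters by 0.5 percentage points, standard deviation

Dawn seems to contradict midnight. At 5.00 min dawn has lost 36.0 % of its substrate and shows 0.6 % of target, yet midnight at 2.00 min holds 20.3 %. But dawn's target goes on climbing, to 8.7 % at 25.0 min, so target trails substrate, and a flask has to be read by how far its clock has run.

So freeze the shape of dawn's curve and let temperature stretch its time axis. The first readings of c(substrate), taken as first-order, give 0.0975 min⁻¹ in dawn and 5.91 min⁻¹ in midnight. Midnight's charge is larger than dawn's, so the 71.1 kJ mol⁻¹ that follows is an apparent activation energy. Over the gap from dawn to green it gives 1.92: this is the clock factor, the minutes of dawn that one minute of green is worth.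

Green's charge of 1.0 M is larger than dawn's 0.67 M and is set aside here, so green's 2.0 min are worth, as an estimate, 3.85 min of dawn. Between dawn's readings at 1.50 min and 5.00 min that reads as 0.403 % of target, a value that carries the scatter of 0.5 percentage points, while the first-order reckoning puts 31.3 % of green's substrate as used. On this estimate green repeats dawn's contradiction.

The forecast names grey as best, with 20 % for violet, 14.5 % for teal, 22 % for grey and 0.7 % for green, between 0 % and 2 %. Its grounds include this: “Target lags substrate in both runs, which points to an intermediate.” For green the clock's estimate stands below the forecast's number.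

The flasks give 25.0 % in violet, 17.0 % in teal, 28.7 % in grey and 0.482 % in green, so grey is best.

    substrate → intermediate A (k = 0.0160 s⁻¹, Ea = 73.0 kJ mol⁻¹)
    intermediate B → side product (k = 0.00340 s⁻¹, Ea = 78.0 kJ mol⁻¹)
    substrate ⇌ intermediate B (K = 2.80, k = 0.00640 s⁻¹, Ea = 86.0 kJ mol⁻¹, ΔH = −12.0 kJ mol⁻¹)
    intermediate B → intermediate D (k = 0.0440 s⁻¹, Ea = 64.0 kJ mol⁻¹)
    intermediate A ⇌ intermediate C (K = 7.50, k = 0.240 s⁻¹, Ea = 71.0 kJ mol⁻¹, ΔH = −14.0 kJ mol⁻¹)
    2 substrate → self-condensation product (k = 0.00820 M⁻¹ s⁻¹, Ea = 62.0 kJ mol⁻¹)
    intermediate D → target (k = 0.240 s⁻¹, Ea = 74.0 kJ mol⁻¹)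
    (constants at 5 °C)

Grey stands 6.7 points above the forecast's number, a number near midnight's last reading of 20.1 % taken over. Green stands 0.079 points from the clock's value, inside the scatter of 0.5 points. Read the same green flask at 8.0 min instead: the factor makes that 15.4 min of dawn, and between dawn's readings at 12.0 min and 20.0 min this reads as 5.32 % of target. That neighbouring flask holds 5.49 %.

The earlier runs and the new flask were generated by integration with made-up constants, noise included.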